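**Retrosynthetic overview**

1. The target is read as a labdane: methyl (13Z)-2α,3α-bis(angeloyloxy)-12,17-dioxolabda-7,13-dien-15-oate (ring A = C1–C5, C10; ring B = C5–C10; C17 = CHO on C8; side chain C11–C16). The C12–C13 bond is made last from a C12 acyl chloride and a (Z)-alkenylzinc, after the two angelates and after the C8 formyl group (C8 ketone → C7=C8 enol triflate → carbonylation).
2. Key disconnection: C4–C5 and C9–C10 together, in one hydrogen-atom-transfer radical cascade of an acyclic triene keto-ester; ring A closes first (C4 to C5), ring B second (C10 to C9).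
3. Enabling feature: C4 with its gem-dimethyl pair is a tertiary radical site (unmasked from an isopropenyl group) in a 1,5-relation to C5 of the C5=C10 alkene, and C9 is the β-carbon of a C8(=O)–C9=C11–C12(=O)O keto-enoate, so the C8 ketone and the C11–C12 arm are in place once ring B has closed.
4. The cis C2/C3 diol comes from D-erythronolactone and is carried as an acetonide; as a cis-fused dioxolane it selects the chair of ring A and so passes its configuration on to C5, C10 and C9.
5. The acyclic precursor is built linearly: erythronolactone acetonide (C1–C4) → acetylide displacement and carboalumination (C5, C10, C20, C6) → ketophosphonate dianion (C7–C9) → glyoxylate olefination (C11, C12).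

Key step: step 8

Assumption (chemistry): the equatorial 9β arrangement of the C9 arm next to the C8 ketone is taken as the thermodynamically preferred one, as in 8-oxo-labdane derivatives; tert-butyl glyoxylate is used freshly distilled.

**Route**

Step 1
Reactants: 1 2,3-O-isopropylidene-D-erythronolactone
Product: 2 (3aR,6aR)-2,2,4-trimethyltetrahydrofuro[3,4-d][1,3]dioxol-4-ol (methyl lactol; both anomers)
Conditions: MeLi (1.1 equiv), THF, −78 °C; aq. NH4Cl
Reagents that add atoms: methyllithium [Li]C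
Why: Mono-addition of an alkyllithium to a γ-lactone stops at the lactol because the tetrahedral lithium alkoxide is stable at −78 °C; the two dioxolane stereocentres (future C2 and C3) are not touched.

Step 2
Reactants: 2 methyl lactol
Product: 3 [(4R,5S)-2,2-dimethyl-5-(prop-1-en-2-yl)-1,3-dioxolan-4-yl]methanol
Conditions: Ph3PCH3Br, KOtBu, THF, 0 °C → rt
Reagents that add atoms: methylenetriphenylphosphorane C=P(c1ccccc1)(c1ccccc1)c1ccccc1
Why: Wittig methylenation of the hydroxy ketone in equilibrium with the lactol gives the isopropenyl group; a lithium-free ylide at low temperature is chosen so that the ketone α-carbon (future C3) of the cis-dioxolane is not epimerised.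

Step 3
Reactants: 3 isopropenyl alcohol
Product: 6 (4R,5S)-2,2-dimethyl-4-(prop-2-yn-1-yl)-5-(prop-1-en-2-yl)-1,3-dioxolane, via primary triflate 4 (not isolated), via silyl alkyne 5 (not isolated)
Conditions: Tf2O, 2,6-lutidine, CH2Cl2, −78 °C; crude triflate, LiC≡CSiMe3 (from Me3SiC≡CH, n-BuLi), THF/DMPU, −78 → −20 °C; then K2CO3, MeOH, rt
Reagents that add atoms: ethynyltrimethylsilane (as its lithium acetylide) C#C[Si](C)(C)C
Why: Displacement of a primary triflate by a lithium acetylide (SN2 at the carbon that becomes C1) followed by protodesilylation; neither dioxolane stereocentre is involved.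

Step 4
Reactants: 6 terminal alkyne
Product: 8 (2E)-4-[(4R,5S)-2,2-dimethyl-5-(prop-1-en-2-yl)-1,3-dioxolan-4-yl]-3-methylbut-2-en-1-ol, via alkenylalane 7 (not isolated)
Conditions: AlMe3 (3 equiv), Cp2ZrCl2 (0.25 equiv), H2O (1 equiv), CH2Cl2, −20 °C; evaporate; n-BuLi, THF, −78 °C; (CH2O)n, −78 °C → rt
Reagents that add atoms: trimethylaluminium C[Al](C)C; formaldehyde (as paraformaldehyde) C=O
Why: Negishi zirconium-catalysed carboalumination adds methyl and aluminium syn across the alkyne with methyl on the internal carbon, and hydroxymethylation of the derived alanate with retention fixes the (E)-trisubstituted C5=C10 alkene.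

Step 5
Reactants: 8 allylic alcohol
Product: 9 (4R,5S)-4-[(2E)-4-bromo-2-methylbut-2-en-1-yl]-2,2-dimethyl-5-(prop-1-en-2-yl)-1,3-dioxolane
Conditions: CBr4, PPh3, CH2Cl2, 0 °C
Reagents that add atoms: carbon tetrabromide BrC(Br)(Br)Br
Why: Appel bromination converts the primary allylic alcohol under neutral conditions, so the acetonide survives and the alkene geometry is kept.

Step 6
Reactants: 9 allylic bromide; 10 dimethyl (2-oxopropyl)phosphonate
Product: 11 dimethyl {(5E)-7-[(4R,5S)-2,2-dimethyl-5-(prop-1-en-2-yl)-1,3-dioxolan-4-yl]-6-methyl-2-oxohept-5-en-1-yl}phosphonate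
Conditions: 10, NaH, THF, 0 °C; n-BuLi, 0 °C; then 9, 0 °C → rt; aq. NH4Cl
Reagents that add atoms: none
Why: The dianion of the β-ketophosphonate reacts at its more basic terminal carbon with the primary allylic bromide (SN2), which adds C7–C9 and keeps the phosphonate for the next olefination.

Step 7
Reactants: 11 ketophosphonate; 12 tert-butyl glyoxylate
Product: 13 tert-butyl (2E,7E)-9-[(4R,5S)-2,2-dimethyl-5-(prop-1-en-2-yl)-1,3-dioxolan-4-yl]-8-methyl-4-oxonona-2,7-dienoate
Conditions: LiCl, iPr2NEt, MeCN, 0 °C → rt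
Reagents that add atoms: none
Why: Horner–Wadsworth–Emmons olefination under the mild LiCl/amine (Masamune–Roush) conditions should give the (E)-keto-enoate without harming this base-sensitive acceptor.

Step 8
Reactants: 13 acyclic triene keto-ester
Product: 14 tert-butyl 2α,3α-(isopropylidenedioxy)-8-oxo-13,14,15,16,17-pentanorlabdan-12-oate
Conditions: Fe(acac)3 (0.3 equiv), PhSiH3 (2.5 equiv), EtOH/(CH2OH)2 5:1, 60 °C, Ar, 5 mM; then DBU (cat.), CH2Cl2, rt
Reagents that add atoms: none
Why: A trivalent iron hydride (from Fe(acac)3 and PhSiH3) transfers a hydrogen atom to the terminal CH2 of the isopropenyl group to give the tertiary C4 radical, which closes ring A by 6-endo-trig attack on C5 of the (E)-C5=C10 alkene; the tertiary C10 radical then closes ring B by 6-exo-trig conjugate (Giese) addition to C9 of the keto-enoate, and the C11 α-ester radical is reduced by divalent iron and protonated by ethanol. The closest known reaction type is the iron-hydride hydrogen-atom-transfer reductive olefin coupling and its use in radical polyene bicyclisations that end on an unsaturated carbonyl acceptor. C5 and C10 are set by a chair transition state for ring A in which the cis-fused dioxolane puts O2 equatorial and O3 axial; the other chair would force O2 axial against the C10 methyl and the axial C4 methyl, so the erythronolactone-derived centres C2 and C3 dictate the absolute configuration, and anti addition across the E alkene gives the trans ring fusion. C9 is set by the equatorial position of the CH2CO2tBu arm in the chair for ring B and, being α to the C8 ketone, is equilibrated to that arrangement by the DBU treatment. The step needs hydrogen-atom transfer to the 1,1-disubstituted alkene before the trisubstituted or the electron-poor alkene, which the accessible terminal CH2 and the electron-poor character of C9=C11 secure, and 6-endo before 5-exo closure, which the methyl on C10 secures (5-exo would join two quaternary carbons).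

Step 9
Reactants: 14 bicyclic keto-ester
Product: 15 tert-butyl 2α,3α-(isopropylidenedioxy)-8-(trifluoromethylsulfonyloxy)-13,14,15,16,17-pentanorlabd-7-en-12-oate
Conditions: KN(SiMe3)2 (1.1 equiv), THF, −78 °C; PhNTf2, −78 → 0 °C
Reagents that add atoms: N-phenylbis(trifluoromethanesulfonimide) O=S(=O)(N(c1ccccc1)S(=O)(=O)C(F)(F)F)C(F)(F)F
Why: Kinetic deprotonation by the bulky amide should occur at the C7 methylene and not at the hindered C9 methine next to the quaternary C10, and O-triflation of that enolate fixes the C7=C8 double bond.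

Step 10
Reactants: 15 enol triflate
Product: 16 tert-butyl 2α,3α-(isopropylidenedioxy)-17-oxo-13,14,15,16-tetranorlabd-7-en-12-oate
Conditions: Pd(PPh3)4 (5 mol%), CO (1 atm), Bu3SnH (slow addition), LiCl, THF, 50 °C
Reagents that add atoms: carbon monoxide [C-]#[O+]
Why: Palladium-catalysed reductive carbonylation of the vinyl triflate (oxidative addition to zerovalent palladium, CO insertion, hydride transfer from tin) delivers the C17 aldehyde on C8 with the double bond held at C7=C8.

Step 11
Reactants: 16 acetonide enal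
Product: 17 tert-butyl 2α,3α-dihydroxy-17-oxo-13,14,15,16-tetranorlabd-7-en-12-oate
Conditions: AcOH/H2O 4:1, 50 °C
Reagents that add atoms: none
Why: Aqueous acetic acid hydrolyses the isopropylidene acetal, while the tert-butyl ester and the enal are stable to this weak acid.

Step 12
Reactants: 17 diol; 18 angelic acid
Product: 20 tert-butyl 2α,3α-bis[(Z)-2-methylbut-2-enoyloxy]-17-oxo-13,14,15,16-tetranorlabd-7-en-12-oate, via mixed anhydride 19 (not isolated)
Conditions: 18 (6 equiv), 2,4,6-trichlorobenzoyl chloride, Et3N, toluene, rt; then 17, 80 °C, no DMAP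
Reagents that add atoms: none
Why: Acylation through the 2,4,6-trichlorobenzoyl mixed anhydride (Yamaguchi esterification) without a nucleophilic catalyst is the established way to esterify hindered secondary alcohols with angelic acid while keeping the Z geometry; the equatorial C2 hydroxyl should react first and heating drives the axial C3 hydroxyl.

Step 13
Reactants: 20 diangelate tert-butyl ester
Product: 21 2α,3α-bis[(Z)-2-methylbut-2-enoyloxy]-17-oxo-13,14,15,16-tetranorlabd-7-en-12-oic acid
Conditions: CF3CO2H/CH2Cl2 1:4, 0 °C → rt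
Reagents that add atoms: none
Why: Acidolysis of the tert-butyl ester (loss of the tert-butyl cation as isobutene) frees the C12 acid, while the angelates, the enal and all stereocentres are inert to cold trifluoroacetic acid.

Step 14
Reactants: 22 methyl but-2-ynoate
Product: 23 methyl (2Z)-3-iodobut-2-enoate
Conditions: NaI, AcOH, 110 °C
Reagents that add atoms: sodium iodide [Na+].[I-]
Why: Hydroiodination of the alkynoate (iodide adds at C3, protonation anti) gives the Z isomer in which iodine and ester are cis, the geometry needed for C13=C14.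

Step 15
Reactants: 21 C12 acid; 23 methyl (2Z)-3-iodobut-2-enoate
Product: 26 methyl (13Z)-2α,3α-bis[(Z)-2-methylbut-2-enoyloxy]-12,17-dioxolabda-7,13-dien-15-oate (CNP0141070.1), via acid chloride 24 (not isolated), via alkenylzinc iodide 25 (not isolated)
Conditions: 21, 1-chloro-N,N,2-trimethylprop-1-en-1-amine, CH2Cl2, 0 °C → rt; separately 23, Zn, LiCl, THF, rt; combine, Pd2(dba)3 (2.5 mol%), P(2-furyl)3 (10 mol%), THF, 0 °C
Reagents that add atoms: none
Why: The acid is turned into its chloride under neutral conditions and coupled with the ester-chelated (Z)-alkenylzinc reagent in a palladium-catalysed Negishi acylation, which proceeds with retention at the alkenyl carbon so that the C12 ketone and the C15 ester end up cis; alkenylzinc halides should not add to the enal or the angelates under these conditions.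

**Compound list**

1 | 2,3-O-isopropylidene-D-erythronolactone, (3aR,6aR)-2,2-dimethyldihydrofuro[3,4-d][1,3]dioxol-4(3aH)-one | CC1(C)O[C@@H](C(=O)O2)[C@H](O1)C2 | starting material
2 | (3aR,6aR)-2,2,4-trimethyltetrahydrofuro[3,4-d][1,3]dioxol-4-ol (methyl lactol, both anomers) | CC1(C)O[C@@H](C(C)(O)O2)[C@H](O1)C2 | intermediate
3 | [(4R,5S)-2,2-dimethyl-5-(prop-1-en-2-yl)-1,3-dioxolan-4-yl]methanol | CC1(C)O[C@@H](C(C)=C)[C@H](O1)CO | intermediate
4 | [(4R,5S)-2,2-dimethyl-5-(prop-1-en-2-yl)-1,3-dioxolan-4-yl]methyl trifluoromethanesulfonate | CC1(C)O[C@@H](C(C)=C)[C@H](O1)COS(=O)(=O)C(F)(F)F | intermediate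
5 | trimethyl{3-[(4R,5S)-2,2-dimethyl-5-(prop-1-en-2-yl)-1,3-dioxolan-4-yl]prop-1-yn-1-yl}silane | CC1(C)O[C@@H](C(C)=C)[C@H](O1)CC#C[Si](C)(C)C | intermediate
6 | (4R,5S)-2,2-dimethyl-4-(prop-2-yn-1-yl)-5-(prop-1-en-2-yl)-1,3-dioxolane | CC1(C)O[C@@H](C(C)=C)[C@H](O1)CC#C | intermediate
7 | dimethyl{(1E)-3-[(4R,5S)-2,2-dimethyl-5-(prop-1-en-2-yl)-1,3-dioxolan-4-yl]-2-methylprop-1-en-1-yl}alumane | CC1(C)O[C@@H](C(C)=C)[C@H](O1)C/C(C)=C/[Al](C)C | intermediate
8 | (2E)-4-[(4R,5S)-2,2-dimethyl-5-(prop-1-en-2-yl)-1,3-dioxolan-4-yl]-3-methylbut-2-en-1-ol | CC1(C)O[C@@H](C(C)=C)[C@H](O1)C/C(C)=C/CO | intermediate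
9 | (4R,5S)-4-[(2E)-4-bromo-2-methylbut-2-en-1-yl]-2,2-dimethyl-5-(prop-1-en-2-yl)-1,3-dioxolane | CC1(C)O[C@@H](C(C)=C)[C@H](O1)C/C(C)=C/CBr | intermediate
10 | dimethyl (2-oxopropyl)phosphonate | CC(=O)CP(=O)(OC)OC | starting material
11 | dimethyl {(5E)-7-[(4R,5S)-2,2-dimethyl-5-(prop-1-en-2-yl)-1,3-dioxolan-4-yl]-6-methyl-2-oxohept-5-en-1-yl}phosphonate | CC1(C)O[C@@H](C(C)=C)[C@H](O1)C/C(C)=C/CCC(=O)CP(=O)(OC)OC | intermediate
12 | tert-butyl glyoxylate (tert-butyl 2-oxoacetate) | O=CC(=O)OC(C)(C)C | starting material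
13 | tert-butyl (2E,7E)-9-[(4R,5S)-2,2-dimethyl-5-(prop-1-en-2-yl)-1,3-dioxolan-4-yl]-8-methyl-4-oxonona-2,7-dienoate | CC1(C)O[C@@H](C(C)=C)[C@H](O1)C/C(C)=C/CCC(=O)/C=C/C(=O)OC(C)(C)C | intermediate
14 | tert-butyl 2α,3α-(isopropylidenedioxy)-8-oxo-13,14,15,16,17-pentanorlabdan-12-oate (trans-decalin; 5α-H, 9α-H, 10β-CH3) | CC1(C)O[C@@H]2[C@H](O1)C[C@]3(C)[C@@H](CC(=O)OC(C)(C)C)C(=O)CC[C@H]3C2(C)C | intermediate
15 | tert-butyl 2α,3α-(isopropylidenedioxy)-8-(trifluoromethylsulfonyloxy)-13,14,15,16,17-pentanorlabd-7-en-12-oate | CC1(C)O[C@@H]2[C@H](O1)C[C@]3(C)[C@@H](CC(=O)OC(C)(C)C)C(OS(=O)(=O)C(F)(F)F)=CC[C@H]3C2(C)C | intermediate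
16 | tert-butyl 2α,3α-(isopropylidenedioxy)-17-oxo-13,14,15,16-tetranorlabd-7-en-12-oate | CC1(C)O[C@@H]2[C@H](O1)C[C@]3(C)[C@@H](CC(=O)OC(C)(C)C)C(C=O)=CC[C@H]3C2(C)C | intermediate
17 | tert-butyl 2α,3α-dihydroxy-17-oxo-13,14,15,16-tetranorlabd-7-en-12-oate | O[C@@H]1[C@H](O)C[C@]2(C)[C@@H](CC(=O)OC(C)(C)C)C(C=O)=CC[C@H]2C1(C)C | intermediate
18 | angelic acid, (Z)-2-methylbut-2-enoic acid | C/C=C(/C)C(=O)O | starting material
19 | (Z)-2-methylbut-2-enoic 2,4,6-trichlorobenzoic anhydride | C/C=C(/C)C(=O)OC(=O)c1c(Cl)cc(Cl)cc1Cl | intermediate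
20 | tert-butyl 2α,3α-bis[(Z)-2-methylbut-2-enoyloxy]-17-oxo-13,14,15,16-tetranorlabd-7-en-12-oate | C/C=C(/C)C(=O)O[C@@H]1[C@H](OC(=O)/C(C)=C\C)C[C@]2(C)[C@@H](CC(=O)OC(C)(C)C)C(C=O)=CC[C@H]2C1(C)C | intermediate
21 | 2α,3α-bis[(Z)-2-methylbut-2-enoyloxy]-17-oxo-13,14,15,16-tetranorlabd-7-en-12-oic acid | C/C=C(/C)C(=O)O[C@@H]1[C@H](OC(=O)/C(C)=C\C)C[C@]2(C)[C@@H](CC(=O)O)C(C=O)=CC[C@H]2C1(C)C | intermediate
22 | methyl but-2-ynoate | CC#CC(=O)OC | starting material
23 | methyl (2Z)-3-iodobut-2-enoate | C/C(I)=C/C(=O)OC | intermediate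
24 | 2α,3α-bis[(Z)-2-methylbut-2-enoyloxy]-17-oxo-13,14,15,16-tetranorlabd-7-en-12-oyl chloride | C/C=C(/C)C(=O)O[C@@H]1[C@H](OC(=O)/C(C)=C\C)C[C@]2(C)[C@@H](CC(=O)Cl)C(C=O)=CC[C@H]2C1(C)C | intermediate
25 | methyl (2Z)-3-(iodozincio)but-2-enoate | C/C([Zn]I)=C/C(=O)OC | intermediate
26 | methyl (13Z)-2α,3α-bis[(Z)-2-methylbut-2-enoyloxy]-12,17-dioxolabda-7,13-dien-15-oate (CNP0141070.1) | C/C=C(/C)C(=O)O[C@@H]1[C@H](OC(=O)/C(C)=C\C)C[C@]2(C)[C@@H](CC(=O)/C(C)=C\C(=O)OC)C(C=O)=CC[C@H]2C1(C)C | target

**Step count and risks**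

Total step count: 15. Longest linear sequence: 14 (steps 1–13 and 15; step 14 prepares the coupling partner).

Steps most likely to fail:

Step 8. The C4 radical may be quenched by a second hydrogen-atom transfer, or the keto-enoate may be reduced by the hydride source, before the slow 6-endo closure onto the unactivated alkene. The fallback makes the same C4 radical without any hydride, by photoredox fragmentation of a tertiary oxalate. It sets out from 11. Mukaiyama hydration of the isopropenyl group (Mn(dpm)3, PhSiH3, O2, iPrOH, 0 °C) should give the tertiary alcohol ketophosphonate F1. Olefination with 12 (LiCl, iPr2NEt, MeCN) should give the hydroxy keto-enoate F2. Acylation with methyl chlorooxoacetate (Et3N, DMAP, CH2Cl2) should give the tertiary methyl oxalate F3, and one equivalent of CsOH in THF/H2O the caesium oxalate F4. Irradiation of F4 with blue light and Ir[dF(CF3)ppy]2(dtbbpy)PF6 in DME/DMF with water should release two molecules of CO2 and run the same 6-endo/6-exo cascade, the final α-ester radical being reduced by the photocatalyst and protonated. The fallback comes back to the route at 14.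

Step 12. Acylation of the hindered axial C3 hydroxyl may stall, and forcing it may isomerise the angeloyl unit from Z to E. The fallback builds both angelates by olefination instead of acylation with angelic acid, and does so before the aldehyde is present. It sets out from 15. Aqueous acetic acid should give the diol triflate F5. Esterification with 2-[bis(2,2,2-trifluoroethoxy)phosphoryl]propanoic acid (N,N'-diisopropylcarbodiimide, DMAP, CH2Cl2) should give the bis(phosphonopropionate) F6. Still–Gennari olefination with acetaldehyde (KN(SiMe3)2, 18-crown-6, THF, −78 °C) should give the diangelate triflate F7 with Z selectivity. Reductive carbonylation of F7 as in step 10 brings the fallback back to the route at 20.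

Step 15. The new cis keto-enoate may isomerise from Z to E, or the organometallic may add to it in conjugate fashion, during the coupling. The fallback takes the Z geometry from a furan ring, in which it cannot be lost. It sets out from 21. N-Hydroxyphthalimide and N,N'-diisopropylcarbodiimide should give the redox-active ester F8. Nickel-catalysed decarboxylative coupling (NiCl2(dme), 4,4'-di-tert-butyl-2,2'-bipyridine, THF/DMF) with (3-methylfuran-2-yl)zinc chloride (from 2-bromo-3-methylfuran, n-BuLi, ZnCl2) should give the 2-alkyl-3-methylfuran F9, in which furan C2 is C12. Singlet oxygen (O2, rose bengal, light, iPr2NEt, CH2Cl2, −78 °C) should open the furan to the (Z)-keto acid F10, which is in equilibrium with its hydroxybutenolide. Methylation with Me3SiCHN2 in MeOH/toluene at 0 °C brings the fallback back to the route at 26.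

**Further compounds**

F1 | step 8 | dimethyl {(5E)-7-[(4R,5R)-5-(2-hydroxypropan-2-yl)-2,2-dimethyl-1,3-dioxolan-4-yl]-6-methyl-2-oxohept-5-en-1-yl}phosphonate | CC1(C)O[C@@H](C(C)(C)O)[C@H](O1)C/C(C)=C/CCC(=O)CP(=O)(OC)OC
F2 | step 8 | tert-butyl (2E,7E)-9-[(4R,5R)-5-(2-hydroxypropan-2-yl)-2,2-dimethyl-1,3-dioxolan-4-yl]-8-methyl-4-oxonona-2,7-dienoate | CC1(C)O[C@@H](C(C)(C)O)[C@H](O1)C/C(C)=C/CCC(=O)/C=C/C(=O)OC(C)(C)C
F3 | step 8 | methyl oxalate of the tertiary alcohol F2 | CC1(C)O[C@@H](C(C)(C)OC(=O)C(=O)OC)[C@H](O1)C/C(C)=C/CCC(=O)/C=C/C(=O)OC(C)(C)C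
F4 | step 8 | caesium oxalate of the tertiary alcohol F2 | CC1(C)O[C@@H](C(C)(C)OC(=O)C(=O)[O-])[C@H](O1)C/C(C)=C/CCC(=O)/C=C/C(=O)OC(C)(C)C.[Cs+]
F5 | step 12 | tert-butyl 2α,3α-dihydroxy-8-(trifluoromethylsulfonyloxy)-13,14,15,16,17-pentanorlabd-7-en-12-oate | O[C@@H]1[C@H](O)C[C@]2(C)[C@@H](CC(=O)OC(C)(C)C)C(OS(=O)(=O)C(F)(F)F)=CC[C@H]2C1(C)C
F6 | step 12 | 2α,3α-bis{2-[bis(2,2,2-trifluoroethoxy)phosphoryl]propanoyloxy} derivative of F5 | CC(C(=O)O[C@@H]1[C@H](OC(=O)C(C)P(=O)(OCC(F)(F)F)OCC(F)(F)F)C[C@]2(C)[C@@H](CC(=O)OC(C)(C)C)C(OS(=O)(=O)C(F)(F)F)=CC[C@H]2C1(C)C)P(=O)(OCC(F)(F)F)OCC(F)(F)F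
F7 | step 12 | tert-butyl 2α,3α-bis[(Z)-2-methylbut-2-enoyloxy]-8-(trifluoromethylsulfonyloxy)-13,14,15,16,17-pentanorlabd-7-en-12-oate | C/C=C(/C)C(=O)O[C@@H]1[C@H](OC(=O)/C(C)=C\C)C[C@]2(C)[C@@H](CC(=O)OC(C)(C)C)C(OS(=O)(=O)C(F)(F)F)=CC[C@H]2C1(C)C
F8 | step 15 | 1,3-dioxoisoindolin-2-yl ester of acid 21 | C/C=C(/C)C(=O)O[C@@H]1[C@H](OC(=O)/C(C)=C\C)C[C@]2(C)[C@@H](CC(=O)ON3C(=O)c4ccccc4C3=O)C(C=O)=CC[C@H]2C1(C)C
F9 | step 15 | 2α,3α-bis[(Z)-2-methylbut-2-enoyloxy]-15,16-epoxylabda-7,12,14-trien-17-al (2-alkyl-3-methylfuran) | C/C=C(/C)C(=O)O[C@@H]1[C@H](OC(=O)/C(C)=C\C)C[C@]2(C)[C@@H](Cc3occc3C)C(C=O)=CC[C@H]2C1(C)C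
F10 | step 15 | (13Z)-2α,3α-bis[(Z)-2-methylbut-2-enoyloxy]-12,17-dioxolabda-7,13-dien-15-oic acid | C/C=C(/C)C(=O)O[C@@H]1[C@H](OC(=O)/C(C)=C\C)C[C@]2(C)[C@@H](CC(=O)/C(C)=C\C(=O)O)C(C=O)=CC[C@H]2C1(C)C
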